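Ring C is disconnected at C4–C4a and O1–C2. Ring A then becomes free 5-methoxyresorcinol, whose carbon flanked by OH and OMe and para to the second OH corresponds to C4a (its neighbouring oxygen becomes O1), while C2–C3–C4 becomes a 2-arylacrolein carrying ring B on the future C3. One aminocatalytic operation should join the two: Friedel–Crafts addition to the CH2 terminus (C4–C4a), enantioselective protonation of the enamine (C3) and lactol closure (O1–C2, ring C). The acrolein carries ring B fully substituted (3'-prenyl, 4'-OMe), with the 2'-hydroxyl masked as a TBS ether. Lactol reduction, Mitsunobu closure and desilylation complete the isoflavan.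

Key step: step 8

Assumption: the quinine-derived amine is taken to give the (3R) series, and its quinidine-derived pseudoenantiomer would replace it, with nothing else changed, if the opposite sense is found; the 2'-oxygen stays silylated from step 4 to step 11 because a free 2'-OH would trap aldehydes 9 and 12 as benzofuran-type hemiacetals and compete in step 10, and fluoride removes the group without the acid that an ortho-prenylphenol does not tolerate.

Step 1
Reactants: 1 2-hydroxy-4-methoxybenzaldehyde; 2 3-chloro-3-methylbut-1-yne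
Product: 3 4-methoxy-2-[(2-methylbut-3-yn-2-yl)oxy]benzaldehyde
Conditions: DBU, CuCl2·2H2O (cat.), MeCN, 0 °C
Reagents that add atoms: none
Why: Copper-catalysed propargylic etherification, in which the copper acetylide of 2 ionises at the tertiary carbon and is captured by the phenoxide; this reaction type tolerates hydrogen-bonded, electron-poor phenols and leaves the aldehyde untouched.

Step 2
Reactants: 3 4-methoxy-2-[(2-methylbut-3-yn-2-yl)oxy]benzaldehyde
Product: 4 4-methoxy-2-[(2-methylbut-3-en-2-yl)oxy]benzaldehyde
Conditions: H2 (1 atm), Pd/CaCO3 poisoned with Pb(OAc)2 (Lindlar catalyst), quinoline, EtOAc, rt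
Reagents that add atoms: none
Why: Lindlar semihydrogenation stops at the terminal alkene and spares the aryl aldehyde; it is done before any heating so that the propargyl ether cannot cyclise to a chromene.

Step 3
Reactants: 4 4-methoxy-2-[(2-methylbut-3-en-2-yl)oxy]benzaldehyde
Product: 6 2-hydroxy-4-methoxy-3-(3-methylbut-2-en-1-yl)benzaldehyde, via ortho-dienone 5 (not isolated)
Conditions: PhNEt2, 140 °C, Ar
Reagents that add atoms: none
Why: Aromatic Claisen rearrangement, in which the [3,3]-sigmatropic shift turns the 1,1-dimethylallyl ether into a prenyl group at C3, the only free ortho position, and tautomerisation of the dienone restores the phenol; the basic solvent suppresses acid-induced chroman formation.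

Step 4
Reactants: 6 2-hydroxy-4-methoxy-3-(3-methylbut-2-en-1-yl)benzaldehyde
Product: 7 2-[(tert-butyldimethylsilyl)oxy]-4-methoxy-3-(3-methylbut-2-en-1-yl)benzaldehyde
Conditions: TBSCl, imidazole, DMF, rt
Reagents that add atoms: tert-butyldimethylsilyl chloride (TBSCl), CC(C)(C)[Si](C)(C)Cl
Why: Standard imidazole-mediated O-silylation of a phenol; salicylaldehyde-type phenols react under these conditions, and the flanking substituents should make the resulting aryl silyl ether robust.

Step 5
Reactants: 7 2-[(tert-butyldimethylsilyl)oxy]-4-methoxy-3-(3-methylbut-2-en-1-yl)benzaldehyde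
Product: 8 tert-butyl[3-methoxy-6-(2-methoxyethenyl)-2-(3-methylbut-2-en-1-yl)phenoxy]dimethylsilane (E/Z mixture)
Conditions: Ph3P(CH2OMe)Cl, NaN(SiMe3)2, THF, 0 °C; then 7, −78 °C → rt
Reagents that add atoms: (methoxymethyl)triphenylphosphonium chloride, COC[P+](c1ccccc1)(c1ccccc1)c1ccccc1.[Cl-]
Why: Wittig methoxymethylenation of an aryl aldehyde; the ylide is preformed with an amide base so that no alkoxide is present to attack the aryl silyl ether, and the alkene geometry is irrelevant because both isomers hydrolyse to the same aldehyde.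

Step 6
Reactants: 8 tert-butyl[3-methoxy-6-(2-methoxyethenyl)-2-(3-methylbut-2-en-1-yl)phenoxy]dimethylsilane
Product: 9 2-{2-[(tert-butyldimethylsilyl)oxy]-4-methoxy-3-(3-methylbut-2-en-1-yl)phenyl}acetaldehyde
Conditions: 1 M aq. HCl, THF, rt
Reagents that add atoms: water, O
Why: Acid-catalysed enol ether hydrolysis, with C-protonation followed by addition of water and loss of methanol; it runs in dilute acid that should leave the trisubstituted alkene and the hindered aryl silyl ether intact.

Step 7
Reactants: 9 2-{2-[(tert-butyldimethylsilyl)oxy]-4-methoxy-3-(3-methylbut-2-en-1-yl)phenyl}acetaldehyde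
Product: 10 2-{2-[(tert-butyldimethylsilyl)oxy]-4-methoxy-3-(3-methylbut-2-en-1-yl)phenyl}prop-2-enal
Conditions: aq. HCHO (37 %), pyrrolidine (10 mol %), EtCO2H (10 mol %), i-PrOH, 45 °C
Reagents that add atoms: formaldehyde, C=O
Why: Amine-catalysed α-methylenation (Mannich condensation with formaldehyde followed by elimination of the amine), the established route from arylacetaldehydes to 2-arylacroleins; the product should be used promptly to avoid self-condensation.

Step 8
Reactants: 10 2-{2-[(tert-butyldimethylsilyl)oxy]-4-methoxy-3-(3-methylbut-2-en-1-yl)phenyl}prop-2-enal; 11 5-methoxybenzene-1,3-diol (5-methoxyresorcinol)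
Product: 13 (3R)-3-{2-[(tert-butyldimethylsilyl)oxy]-4-methoxy-3-(3-methylbut-2-en-1-yl)phenyl}-5-methoxy-3,4-dihydro-2H-chromene-2,7-diol (mixture of C2 epimers), via open hydroxy aldehyde 12 (not isolated)
Conditions: 9-amino-9-deoxy-epi-quinine (20 mol %), CF3CO2H (40 mol %), 11 (3 equiv), slow addition of 10, CHCl3, 0 °C
Reagents that add atoms: none
Why: Proposed new method: the primary amine of the catalyst condenses with the α-branched enal 10 to a catalyst-bound iminium ion, C4 of 11 (the carbon between OH and OMe, para to the other OH) attacks the unsubstituted CH2 terminus in a Friedel–Crafts-type conjugate addition, and the catalyst-bound aryl-conjugated enamine is protonated at the future C3 by the quinuclidinium group of the same catalyst before hydrolysis releases aldehyde 12. The closest known reaction types are primary-amine iminium-catalysed conjugate additions to α-substituted acroleins that end in an enantioselective protonation, and amine-catalysed annulations of electron-rich phenols with enals to chroman-2-ols; their combination on a 2-arylacrolein with a resorcinol is not established. Ring C closes by 6-exo-trig attack of the neighbouring ring A hydroxyl on the aldehyde, which stores the enolisable α-aryl aldehyde as lactol 13 and so shields C3 from racemisation. C3 is set under catalyst control by proton delivery within the chiral ammonium–enamine assembly, whereas the anomeric C2 is uncontrolled and is removed in step 9. The step needs site selectivity for C4/C6 over C2 of 11, which rests on the two equivalent positions, on activation by the para hydroxyl and on the greater crowding between two hydroxyls; it also needs mono-alkylation (excess 11, slow addition of 10) and a silent ring B oxygen (blocked as the hindered silyl ether).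

Step 9
Reactants: 13 (3R)-3-{2-[(tert-butyldimethylsilyl)oxy]-4-methoxy-3-(3-methylbut-2-en-1-yl)phenyl}-5-methoxy-3,4-dihydro-2H-chromene-2,7-diol
Product: 14 4-[(2R)-2-{2-[(tert-butyldimethylsilyl)oxy]-4-methoxy-3-(3-methylbut-2-en-1-yl)phenyl}-3-hydroxypropyl]-5-methoxybenzene-1,3-diol
Conditions: NaBH4, MeOH/THF, −20 → 0 °C; aq. NH4Cl
Reagents that add atoms: none
Why: Borohydride reduction of a lactol, in which hydride adds to the carbonyl of the ring-opened hydroxy aldehyde tautomer that the hemiacetal keeps in equilibrium (the open form 12 already met in step 8); at low temperature hydride transfer should outpace enolisation so that C3 is retained, and the silyl ether and prenyl group are inert.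

Step 10
Reactants: 14 4-[(2R)-2-{2-[(tert-butyldimethylsilyl)oxy]-4-methoxy-3-(3-methylbut-2-en-1-yl)phenyl}-3-hydroxypropyl]-5-methoxybenzene-1,3-diol
Product: 15 (3R)-3-{2-[(tert-butyldimethylsilyl)oxy]-4-methoxy-3-(3-methylbut-2-en-1-yl)phenyl}-5-methoxy-3,4-dihydro-2H-chromen-7-ol
Conditions: PPh3, DIAD, THF (high dilution), 0 °C → rt
Reagents that add atoms: none
Why: Intramolecular Mitsunobu etherification, in which the primary alcohol is activated as its alkoxyphosphonium salt and displaced by the ortho phenol in a 6-exo-tet closure; the para hydroxyl can react only intermolecularly, which dilution disfavours, and substitution at the CH2 carbon leaves C3 untouched.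

Step 11
Reactants: 15 (3R)-3-{2-[(tert-butyldimethylsilyl)oxy]-4-methoxy-3-(3-methylbut-2-en-1-yl)phenyl}-5-methoxy-3,4-dihydro-2H-chromen-7-ol
Product: 16 (3R)-3-[2-hydroxy-4-methoxy-3-(3-methylbut-2-en-1-yl)phenyl]-5-methoxy-3,4-dihydro-2H-chromen-7-ol
Conditions: Bu4NF, AcOH (1:1), THF, 0 °C → rt
Reagents that add atoms: none
Why: Fluoride-induced cleavage of an aryl silyl ether; acetic acid buffering keeps the electron-rich phenols protonated, and no acid strong enough to cyclise the ortho-prenylphenol is present.

Compound list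
1 | 2-hydroxy-4-methoxybenzaldehyde | COc1ccc(C=O)c(O)c1 | starting material
2 | 3-chloro-3-methylbut-1-yne | CC(C)(Cl)C#C | starting material
3 | 4-methoxy-2-[(2-methylbut-3-yn-2-yl)oxy]benzaldehyde | COc1ccc(C=O)c(OC(C)(C)C#C)c1 | intermediate
4 | 4-methoxy-2-[(2-methylbut-3-en-2-yl)oxy]benzaldehyde | COc1ccc(C=O)c(OC(C)(C)C=C)c1 | intermediate
5 | 4-methoxy-5-(3-methylbut-2-en-1-yl)-6-oxocyclohexa-1,3-diene-1-carbaldehyde (ortho-dienone, racemic) | O=CC1=CC=C(OC)C(CC=C(C)C)C1=O | intermediate (not isolated)
6 | 2-hydroxy-4-methoxy-3-(3-methylbut-2-en-1-yl)benzaldehyde | COc1ccc(C=O)c(O)c1CC=C(C)C | intermediate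
7 | 2-[(tert-butyldimethylsilyl)oxy]-4-methoxy-3-(3-methylbut-2-en-1-yl)benzaldehyde | COc1ccc(C=O)c(O[Si](C)(C)C(C)(C)C)c1CC=C(C)C | intermediate
8 | tert-butyl[3-methoxy-6-(2-methoxyethenyl)-2-(3-methylbut-2-en-1-yl)phenoxy]dimethylsilane (E/Z mixture) | COC=Cc1ccc(OC)c(CC=C(C)C)c1O[Si](C)(C)C(C)(C)C | intermediate
9 | 2-{2-[(tert-butyldimethylsilyl)oxy]-4-methoxy-3-(3-methylbut-2-en-1-yl)phenyl}acetaldehyde | O=CCc1ccc(OC)c(CC=C(C)C)c1O[Si](C)(C)C(C)(C)C | intermediate
10 | 2-{2-[(tert-butyldimethylsilyl)oxy]-4-methoxy-3-(3-methylbut-2-en-1-yl)phenyl}prop-2-enal | C=C(C=O)c1ccc(OC)c(CC=C(C)C)c1O[Si](C)(C)C(C)(C)C | intermediate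
11 | 5-methoxybenzene-1,3-diol (5-methoxyresorcinol) | COc1cc(O)cc(O)c1 | starting material
12 | (2R)-2-{2-[(tert-butyldimethylsilyl)oxy]-4-methoxy-3-(3-methylbut-2-en-1-yl)phenyl}-3-(2,4-dihydroxy-6-methoxyphenyl)propanal | COc1cc(O)cc(O)c1C[C@H](c1ccc(OC)c(CC=C(C)C)c1O[Si](C)(C)C(C)(C)C)C=O | intermediate (not isolated)
13 | (3R)-3-{2-[(tert-butyldimethylsilyl)oxy]-4-methoxy-3-(3-methylbut-2-en-1-yl)phenyl}-5-methoxy-3,4-dihydro-2H-chromene-2,7-diol (C2 epimers) | COc1cc(O)cc2c1C[C@H](c1ccc(OC)c(CC=C(C)C)c1O[Si](C)(C)C(C)(C)C)C(O)O2 | intermediate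
14 | 4-[(2R)-2-{2-[(tert-butyldimethylsilyl)oxy]-4-methoxy-3-(3-methylbut-2-en-1-yl)phenyl}-3-hydroxypropyl]-5-methoxybenzene-1,3-diol | COc1cc(O)cc(O)c1C[C@H](c1ccc(OC)c(CC=C(C)C)c1O[Si](C)(C)C(C)(C)C)CO | intermediate
15 | (3R)-3-{2-[(tert-butyldimethylsilyl)oxy]-4-methoxy-3-(3-methylbut-2-en-1-yl)phenyl}-5-methoxy-3,4-dihydro-2H-chromen-7-ol | COc1cc(O)cc2c1C[C@H](c1ccc(OC)c(CC=C(C)C)c1O[Si](C)(C)C(C)(C)C)CO2 | intermediate
16 | (3R)-3-[2-hydroxy-4-methoxy-3-(3-methylbut-2-en-1-yl)phenyl]-5-methoxy-3,4-dihydro-2H-chromen-7-ol | COc1cc(O)cc2c1C[C@H](c1ccc(OC)c(CC=C(C)C)c1O)CO2 | target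

Total step count: 11. Longest linear sequence: 11 steps (1 → 16); 2 and 11 enter at steps 1 and 8.

Steps most likely to fail

Step 8. The enamine may be protonated unselectively by the excess phenol or by adventitious water, the resorcinol may react through the carbon between its two hydroxyls, the electron-rich lactol may be alkylated a second time, or the acrolein may oligomerise before it is consumed. The fallback sets the stereocentre by a chiral-auxiliary enolate benzylation; it sets out from 9 and comes back at 14. Aldehyde 9 would be oxidised (NaClO2, NaH2PO4, 2-methylbut-2-ene, t-BuOH/H2O) to 2-{2-[(tert-butyldimethylsilyl)oxy]-4-methoxy-3-(3-methylbut-2-en-1-yl)phenyl}acetic acid F1, which would be coupled through its pivaloyl mixed anhydride (PivCl, Et3N) with lithiated (R)-4-benzyl-1,3-oxazolidin-2-one to give (4R)-4-benzyl-3-(arylacetyl)-1,3-oxazolidin-2-one F2. In parallel, commercial 2,4-dihydroxy-6-methoxybenzaldehyde (COc1cc(O)cc(O)c1C=O) would be bis-allylated (allyl bromide, K2CO3, DMF) to 2,4-bis(allyloxy)-6-methoxybenzaldehyde F3, reduced (NaBH4, MeOH) to [2,4-bis(allyloxy)-6-methoxyphenyl]methanol F4, and converted (PBr3, Et2O, −20 °C, used at once) into 2-(bromomethyl)-1-methoxy-3,5-bis(allyloxy)benzene F5. The sodium enolate of F2 (NaN(SiMe3)2, THF, −78 °C) should be alkylated by F5 on the face opposite the benzyl group of the auxiliary; with the (R)-auxiliary and the aryl group in the place of the usual alkyl group, this should give the (2R)-2-aryl-3-[2,4-bis(allyloxy)-6-methoxyphenyl]propanoyl oxazolidinone F6. LiBH4 (THF, MeOH, 0 °C) would then remove the auxiliary reductively to give (2R)-3-[2,4-bis(allyloxy)-6-methoxyphenyl]-2-aryl-propan-1-ol F7, and Pd(PPh3)4 with morpholine in THF would remove both allyl groups without touching the prenyl group or the silyl ether, giving 14, after which steps 10 and 11 follow unchanged.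

Step 10. The activated alcohol may be intercepted intermolecularly by the para hydroxyl (oligomers) or by the reduced azodicarboxylate, or may undergo β-elimination. The fallback separates activation from ring closure; it sets out from 14 and comes back at 15. An Appel reaction (CBr4, PPh3, CH2Cl2, 0 °C), to which phenols are inert, should convert the primary alcohol into 4-[(2R)-3-bromo-2-{2-[(tert-butyldimethylsilyl)oxy]-4-methoxy-3-(3-methylbut-2-en-1-yl)phenyl}propyl]-5-methoxybenzene-1,3-diol F8. Slow addition of F8 to K2CO3 in dry acetone at high dilution should then close ring C by intramolecular Williamson etherification through the ortho phenoxide, giving 15.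

Step 9. The ring-opened α-aryl aldehyde may enolise in the basic borohydride medium and erode the configuration at C3, or the silyl group may migrate to the new primary oxygen or be lost. The fallback avoids the basic open-chain stage; it sets out from 13 and comes back at 15, so that step 10 is bypassed as well. Ionic reduction of the lactol (Et3SiH, BF3·OEt2, CH2Cl2, −78 °C) through the cyclic oxocarbenium ion should give chroman 15 directly. The low temperature and excess silane serve to outrun both proton loss from the oxocarbenium ion and any reaction of the prenyl alkene. This fallback makes no compound outside the list (F0).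

Further compounds
F1 | step 8 | 2-{2-[(tert-butyldimethylsilyl)oxy]-4-methoxy-3-(3-methylbut-2-en-1-yl)phenyl}acetic acid | OC(=O)Cc1ccc(OC)c(CC=C(C)C)c1O[Si](C)(C)C(C)(C)C
F2 | step 8 | (4R)-4-benzyl-3-(2-{2-[(tert-butyldimethylsilyl)oxy]-4-methoxy-3-(3-methylbut-2-en-1-yl)phenyl}acetyl)-1,3-oxazolidin-2-one | O=C(Cc1ccc(OC)c(CC=C(C)C)c1O[Si](C)(C)C(C)(C)C)N1[C@H](Cc2ccccc2)COC1=O
F3 | step 8 | 2,4-bis(allyloxy)-6-methoxybenzaldehyde | C=CCOc1cc(OC)c(C=O)c(OCC=C)c1
F4 | step 8 | [2,4-bis(allyloxy)-6-methoxyphenyl]methanol | C=CCOc1cc(OC)c(CO)c(OCC=C)c1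
F5 | step 8 | 2-(bromomethyl)-1-methoxy-3,5-bis(allyloxy)benzene | C=CCOc1cc(OC)c(CBr)c(OCC=C)c1
F6 | step 8 | (4R)-4-benzyl-3-[(2R)-3-[2,4-bis(allyloxy)-6-methoxyphenyl]-2-{2-[(tert-butyldimethylsilyl)oxy]-4-methoxy-3-(3-methylbut-2-en-1-yl)phenyl}propanoyl]-1,3-oxazolidin-2-one | C=CCOc1cc(OC)c(C[C@H](c2ccc(OC)c(CC=C(C)C)c2O[Si](C)(C)C(C)(C)C)C(=O)N2[C@H](Cc3ccccc3)COC2=O)c(OCC=C)c1
F7 | step 8 | (2R)-3-[2,4-bis(allyloxy)-6-methoxyphenyl]-2-{2-[(tert-butyldimethylsilyl)oxy]-4-methoxy-3-(3-methylbut-2-en-1-yl)phenyl}propan-1-ol | C=CCOc1cc(OC)c(C[C@H](c2ccc(OC)c(CC=C(C)C)c2O[Si](C)(C)C(C)(C)C)CO)c(OCC=C)c1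
F8 | step 10 | 4-[(2R)-3-bromo-2-{2-[(tert-butyldimethylsilyl)oxy]-4-methoxy-3-(3-methylbut-2-en-1-yl)phenyl}propyl]-5-methoxybenzene-1,3-diol | COc1cc(O)cc(O)c1C[C@H](c1ccc(OC)c(CC=C(C)C)c1O[Si](C)(C)C(C)(C)C)CBr
F0 | step 9 | none | none
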